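In a one-step world a flask at full reagent loses substrate on one clock, whatever the charge. These flasks are fed through gas, so I wanted the factor by which the charge slows that clock.

in all of them: gas 200 mM (held)

| charge | substrate | remark | time |
|---|---|---|---|
| south | 0.14 M | run made earlier |  |
| south-east | 0.49 M | run made earlier |  |
| north-east | 2.3 M | run made earlier |  |
| cedar | 0.12 M |  | 25 h |
| elm | 0.25 M |  | 25 h |
| oak | 0.50 M |  | 25 h |
| larch | 1.0 M |  | 25 h |
| ash | 2.0 M |  | 25 h |

| run | time / h | triple product / % | substrate / % |
|---|---|---|---|
| south | 2.00 | 3 | 62 |
| south | 4.00 | 7 | 31 |
| south | 8.00 | 24 | 5 |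
| south | 12.0 | 42 | 3 |
| south | 25.0 | 80 | 1 |
| south-east | 2.00 | 1 | 70 |
| south-east | 4.00 | 1 | 44 |
| south-east | 8.00 | 10 | 13 |
| south-east | 12.0 | 29 | 4 |
| south-east | 25.0 | 71 | 0 |
| north-east | 5.00 | 3 | 70 |
| north-east | 10.0 | 1 | 51 |
| north-east | 15.0 | 7 | 30 |
| north-east | 20.0 | 12 | 16 |
| north-east | 25.0 | 16 | 6 |

(each reading ± 2 percentage points)

1. [triple product] at the end for cedar, elm, oak, larch, ash, in this order
2. how the row runs (hardly changes / rises, then falls / falls all the way / rises all the way / falls, then rises)

- at the start none of reagent is dissolved
- the numbers in the tables scatter by 2 percentage points (one standard deviation)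
- on the list of suspects stand: reagent + double product -> triple product + by-product; gas <-> reagent; reagent + mono adduct -> double product + by-product; substrate + reagent -> mono adduct + by-product
- "hardly changes" means that all values lie within two and a half points (for a concentration: within two and a half percent of the largest)

I did not take either south or north-east as standing at full reagent, so I read the clock and the supply from the two together. I assumed the mono adduct step to be fast and settled, so that each substrate lost costs two reagent at once, and I let uptake shrink in proportion as reagent fills towards 200 mM. Balancing uptake against use then makes the inverse pseudo-first-order rate of substrate a sum: the inverse clock at full reagent, plus twice the substrate standing over the uptake into an empty flask. South fell from 62% to 31% between 2.00 h and 4.00 h, an inverse rate of 2.89 h at a mean substrate of 0.0651 M. North-east fell from 51% to 16% between 10.0 h and 20.0 h, an inverse rate of 8.63 h at a mean substrate of 0.770 M. From these readings the uptake into an empty flask comes to 0.246 M h⁻¹ and the inverse clock to 2.36 h.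

Uptake divided by twice the clock gives 0.289 M, the choke load: the substrate standing in a flask when reagent sits at half its saturation. Free reagent is then saturation divided by one plus substrate over choke load, and each step using reagent slows by that divisor.

Once reagent has settled, the starting divisor is 1.41 for cedar, 4.46 for larch and 7.91 for ash. On that reckoning the substrate half-life of 1.64 h at full reagent becomes 12.9 h in ash at its starting charge. The slowing fades as substrate falls, and summed over a run it adds twice the charge over the uptake: 8.14 h in larch and 16.3 h in ash, out of 25 h. Through those hours the triple step stays slowed too, so I expected its percentage to fall along the row, and hard at ash.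

The forecast, which put “relative step rates of about 1 : 0.6 : 0.25” where I took the second step as fast, gave 0.098 M, 0.195 M, 0.35 M, 0.48 M and 0.38 M: rises, then falls.

    reagent + double product → triple product + by-product (k = 0.380 M⁻¹ h⁻¹)
    gas ⇌ reagent, rate k2*(csat - [reagent]) (kL = 1.20 h⁻¹)
    reagent + mono adduct → double product + by-product (k = 13.0 M⁻¹ h⁻¹)
    substrate + reagent → mono adduct + by-product (k = 2.30 M⁻¹ h⁻¹)

The flasks gave 0.0938 M, 0.189 M, 0.350 M, 0.562 M and 0.527 M: rises, then falls, turning near 1.4 M. At 25.0 h ash held 26.4% triple product and 67.8% double product. At 12.5 h ash still had 37.1% of its substrate, and the choke load turns that into 0.0561 M free reagent, where ash held 0.0443 M. Larch at 12.5 h, with 13.5% of its substrate left, reckons to 0.136 M, and larch held 0.108 M.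

The readings are simulated with constants of no real substance; scatter was added.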